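## Retrosynthetic overview

1. Target ⇐ Zn-induced fragmentation of a 17-bromo-11β,16-oxolane, the ether that carries the 11β-oxygen and masks the 16-methylene.
2. 2β,3β-Diol ⇐ 1-en-3-one (conjugate reduction, enolate hydroxylation, ketone reduction) ⇐ 1-en-3β-ol.
3. 19,20-δ-Lactone (C20–O bond) ⇐ lactonising opening of a 1α,10α-cyclopropane (C20) next to a 2α-ol ⇐ Simmons–Smith on the 1(10)-en-2α-ol ⇐ 3-alkoxide-triggered allylic transposition and hydrolysis of the 19,10-lactone.
4. 11β–O bond ⇐ 1,5-hydrogen transfer to a C16 alkoxy radical ⇐ 16-norketone + LiCH2Br ⇐ ozonolysis, after 13-deoxygenation.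
5. Carbocyclic rings A–D come intact from gibberellic acid; new rings form in the order oxolane (step 7), cyclopropane (step 9), δ-lactone (step 10).

Assumption: gibberellic acid, a bulk fermentation product, is taken as a cheap commercial starting material; gibberellane numbering is used (C7 = carboxyl on C6, C19 and C20 = lactone carbons).

## Route

Step 1
Reactants: 1 gibberellic acid
Product: 2 gibberellic acid 2-(trimethylsilyl)ethyl ester (ester at C7)
Conditions: Me3SiCH2CH2OH (5 equiv), EDC·HCl, DMAP (0.2 equiv), CH2Cl2/THF, 0 → 23 °C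
Reagents that add atoms: 2-(trimethylsilyl)ethanol, C[Si](C)(C)CCO
Why: Steglich esterification of the only carboxylic acid gives a fluoride-cleavable ester that later falls together with the silyl ether; no stereocentre is touched.

Step 2
Reactants: 2 gibberellic acid 2-(trimethylsilyl)ethyl ester
Product: 3 3-O-TBS-gibberellic acid 2-(trimethylsilyl)ethyl ester
Conditions: TBSCl, imidazole, DMF, 23 °C
Reagents that add atoms: tert-butyldimethylsilyl chloride, CC(C)(C)[Si](C)(C)Cl
Why: Imidazole-mediated silylation takes the secondary 3β-OH and leaves the tertiary bridgehead 13-OH; the ether shields the 3-oxygen through the ring D operations (oxalylation, organolithium addition, alkoxy-radical chemistry) until it is needed free in step 8.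

Step 3
Reactants: 3 3-O-TBS-gibberellic acid 2-(trimethylsilyl)ethyl ester
Product: 4 13-O-(methoxyoxalyl)-3-O-TBS-gibberellic acid 2-(trimethylsilyl)ethyl ester
Conditions: ClCOCO2Me, DMAP, pyridine, CH2Cl2, 0 → 23 °C
Reagents that add atoms: methyl chlorooxoacetate, COC(=O)C(Cl)=O
Why: DMAP-catalysed acylation of the tertiary 13-OH by the highly electrophilic oxalyl half-ester chloride installs the radical leaving group.

Step 4
Reactants: 4 13-O-(methoxyoxalyl)-3-O-TBS-gibberellic acid 2-(trimethylsilyl)ethyl ester
Product: 5 13-deoxy-3-O-TBS-gibberellic acid 2-(trimethylsilyl)ethyl ester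
Conditions: Bu3SnH, AIBN (cat.), toluene, 110 °C
Reagents that add atoms: none
Why: Tin-hydride radical deoxygenation of a tertiary methyl oxalate (Barton–McCombie type), a method used on 13-hydroxygibberellins; the bridgehead radical can only be reduced with retention.

Step 5
Reactants: 5 13-deoxy-3-O-TBS-gibberellic acid 2-(trimethylsilyl)ethyl ester
Product: 6 17-nor-16-oxo derivative of 5 (ring D ketone)
Conditions: O3, CH2Cl2/pyridine, −78 °C; then Me2S
Reagents that add atoms: ozone, [O-][O+]=O
Why: Ozonolysis cleaves the electron-rich 1,1-disubstituted 16-ene, while the 1-ene, deactivated by two allylic C–O bonds, survives.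

Step 6
Reactants: 6 17-nor-16-oxo compound, 7 dibromomethane
Product: 8 17-bromo-16-hydroxy compound (16-OH endo, facing C11; CH2Br exo)
Conditions: CH2Br2 (3 equiv), n-BuLi (2.5 equiv, added last), THF, −78 °C; AcOH, −78 °C
Reagents that add atoms: dibromomethane (7), BrCBr
Why: Bromomethyllithium made by Br/Li exchange in the presence of the ketone (Barbier mode) adds 1,2 from the exo face (the side of the C14 bridge; the endo face is blocked by axial H-11β), which sets C16 with its oxygen endo and close to H-11β.

Step 7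
Reactants: 8 17-bromo-16-hydroxy compound
Product: 9 17-bromo-11β,16-epoxy compound (oxolane bridging C11β and C16)
Conditions: PhI(OAc)2 (1.6 equiv), I2 (1.0 equiv), cyclohexane/CH2Cl2, visible light, 25 °C
Reagents that add atoms: none
Why: Suárez hypoiodite reaction: the C16 alkoxy radical abstracts the syn-axial H-11β by 1,5-hydrogen atom transfer and oxidative C–O closure gives the oxolane, which fixes the 11β-oxygen (only the β face of C11 can be bridged to C16) and masks the future 16-ene.

Step 8
Reactants: 9 17-bromo-11β,16-epoxy compound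
Product: 12 2α,3β-dihydroxy-1(10)-ene-7,19-dioic acid (17-bromo-11β,16-ether intact), via 3β-hydroxy lactone acid 10 (not isolated), via isolactone acid 11 (not isolated)
Conditions: Bu4NF (4 equiv), THF, 23 °C; then 1 M aq KOH (8 equiv), 23 °C; then 1 M HCl to pH 3, 0 °C
Reagents that add atoms: potassium hydroxide, [K+].[OH-]
Why: Fluoride removes the 3-O-silyl group and, by β-elimination of Me3SiF and ethene, the 2-(trimethylsilyl)ethyl ester; the freed 3-alkoxide then takes part in the allylic lactone transposition known for gibberellic acid in aqueous alkali (anti SN2′ participation at C2, then closure of the C19 carboxylate on C2 from the α face), which gives the 19,2α-lactone and sets C2, and hydroxide saponifies this strained bridged isolactone; the neopentyl bromide and the bridging ether are inert.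

Step 9
Reactants: 12 2α,3β-dihydroxy-1(10)-ene-7,19-dioic acid, 13 diiodomethane
Product: 14 1α,10α-methano-2α,3β-dihydroxy-7,19-dioic acid (cyclopropane carbon = future C20, on the α face)
Conditions: Et2Zn (10 equiv), CH2I2 (10 equiv), CH2Cl2, 0 → 23 °C; 1 M HCl work-up, 0 °C
Reagents that add atoms: diiodomethane (13), ICI
Why: Hydroxyl-directed Simmons–Smith (Furukawa) cyclopropanation: the allylic 2α zinc alkoxide, seconded by the α-oriented zinc carboxylate at C19, delivers CH2 to the α face of the 1(10)-ene, which sets the quaternary C10 with C20 α, cis to the C19 carboxyl; the homoallylic 3β-alkoxide is a much weaker director.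

Step 10
Reactants: 14 1α,10α-methano-2α,3β-dihydroxy-7,19-dioic acid
Product: 15 3β-hydroxy-1-ene 19,20-lactone 7-carboxylic acid (bromo ether intact)
Conditions: TsOH·H2O (10 mol %), (CF3)2CHOH/CH2Cl2 1:4, 0 → 23 °C
Reagents that add atoms: none
Why: Proposed new method: an acid-triggered lactonising cyclopropylcarbinyl-to-homoallyl rearrangement, in which ionisation of the 2α-OH (the neopentyl 3β-OH cannot ionise) gives a cyclopropylcarbinyl cation whose charge is relayed into the exocyclic C1–C20 bond (the cyclopropane bond that overlaps best with the empty p orbital at C2), and the C19 carboxyl, held 1,3-diaxial to C20 on the α face and in line with the back side of the C1–C20 bond, closes a six-membered ring on the CH2 carbon (new C20–O bond) as C1=C2 forms; in the conformer that holds the carboxyl axial over C20, H-3α is equatorial and lies near the nodal plane of that p orbital, which disfavours a pinacol-type hydride shift; capture at C2 (cyclopropyl isolactone) or at tertiary C10 (ring-expanded lactone) gives esters that re-ionise under these conditions whereas the primary alkyl ester does not, so the δ-lactone is the sink, and no stereocentre is created (C10 was set in step 9, C3 is untouched); the closest known reactions are the Julia–Johnson homoallylic rearrangement of cyclopropylcarbinols with halide and the retro-i-steroid rearrangement with external oxygen nucleophiles, neither shown with an internal carboxylic acid attacking the cyclopropane CH2 to build a lactone.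

Step 11
Reactants: 15 3β-hydroxy-1-ene 19,20-lactone 7-carboxylic acid
Product: 16 1-en-3-one 19,20-lactone 7-carboxylic acid (bromo ether intact)
Conditions: Dess–Martin periodinane, CH2Cl2, 23 °C
Reagents that add atoms: none
Why: Dess–Martin oxidation of the allylic alcohol to the enone under neutral conditions; acid, lactone and bromo ether are inert.

Step 12
Reactants: 16 1-en-3-one 19,20-lactone 7-carboxylic acid
Product: 18 2β,3β-dihydroxy 19,20-lactone 7-carboxylic acid (17-bromo-11β,16-ether intact), via hydroxy ketone 17 (not isolated)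
Conditions: KBH(s-Bu)3 (2.2 equiv), THF, −78 °C; 2-(phenylsulfonyl)-3-phenyloxaziridine (1.3 equiv), −78 °C; KBH(s-Bu)3 (3 equiv), −78 → −40 °C; AcOH, −78 °C
Reagents that add atoms: 2-(phenylsulfonyl)-3-phenyloxaziridine (Davis reagent), O=S(=O)(c1ccccc1)N1OC1c1ccccc1
Why: Conjugate reduction by the hindered borohydride gives the C2=C3 enolate, which the Davis oxaziridine hydroxylates on the only open (β, exo) face of the lactone-bridged ring A (sets C2), and the same bulky hydride then attacks C3 equatorially to give the axial 3β-alcohol (sets C3), as in such reductions of 3-oxogibberellins and 4,4-disubstituted 3-ketoterpenoids.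

Step 13
Reactants: 18 2β,3β-dihydroxy bromo ether acid
Product: 19 target (2β,3β,11β-trihydroxy-16-ene 19,20-lactone 7-carboxylic acid)
Conditions: Zn dust (activated, 20 equiv), NH4Cl, EtOH/H2O 4:1, 70 °C
Reagents that add atoms: none
Why: Boord-type reductive fragmentation (zinc insertion into C–Br, then β-elimination of the ether oxygen) regenerates the 16(17)-methylene regiospecifically and releases the 11β-alkoxide with its configuration untouched.

## Compound list

1 | gibberellic acid | C=C1C[C@]23C[C@@]1(O)CC[C@H]2[C@@]12C=C[C@H](O)[C@@](C)(C(=O)O1)[C@H]2[C@@H]3C(=O)O | starting material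
2 | gibberellic acid 2-(trimethylsilyl)ethyl ester | C=C1C[C@]23C[C@@]1(O)CC[C@H]2[C@@]12C=C[C@H](O)[C@@](C)(C(=O)O1)[C@H]2[C@@H]3C(=O)OCC[Si](C)(C)C | intermediate
3 | 3-O-TBS-gibberellic acid 2-(trimethylsilyl)ethyl ester | C=C1C[C@]23C[C@@]1(O)CC[C@H]2[C@@]12C=C[C@H](O[Si](C)(C)C(C)(C)C)[C@@](C)(C(=O)O1)[C@H]2[C@@H]3C(=O)OCC[Si](C)(C)C | intermediate
4 | 13-O-(methoxyoxalyl)-3-O-TBS-gibberellic acid 2-(trimethylsilyl)ethyl ester | C=C1C[C@]23C[C@@]1(OC(=O)C(=O)OC)CC[C@H]2[C@@]12C=C[C@H](O[Si](C)(C)C(C)(C)C)[C@@](C)(C(=O)O1)[C@H]2[C@@H]3C(=O)OCC[Si](C)(C)C | intermediate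
5 | 13-deoxy-3-O-TBS-gibberellic acid 2-(trimethylsilyl)ethyl ester | C=C1C[C@]23C[C@H]1CC[C@H]2[C@@]12C=C[C@H](O[Si](C)(C)C(C)(C)C)[C@@](C)(C(=O)O1)[C@H]2[C@@H]3C(=O)OCC[Si](C)(C)C | intermediate
6 | 17-nor-16-oxo derivative of 5 | O=C1C[C@]23C[C@H]1CC[C@H]2[C@@]12C=C[C@H](O[Si](C)(C)C(C)(C)C)[C@@](C)(C(=O)O1)[C@H]2[C@@H]3C(=O)OCC[Si](C)(C)C | intermediate
7 | dibromomethane | BrCBr | starting material
8 | 17-bromo-16-hydroxy compound (16-OH endo) | BrC[C@]1(O)C[C@]23C[C@H]1CC[C@H]2[C@@]12C=C[C@H](O[Si](C)(C)C(C)(C)C)[C@@](C)(C(=O)O1)[C@H]2[C@@H]3C(=O)OCC[Si](C)(C)C | intermediate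
9 | 17-bromo-11β,16-epoxy compound | BrC[C@]14C[C@]23C[C@H]1C[C@H](O4)[C@H]2[C@@]12C=C[C@H](O[Si](C)(C)C(C)(C)C)[C@@](C)(C(=O)O1)[C@H]2[C@@H]3C(=O)OCC[Si](C)(C)C | intermediate
10 | 3β-hydroxy-1-ene 19,10-lactone 7-carboxylic acid with the bromo ether (desilylated 9) | BrC[C@]14C[C@]23C[C@H]1C[C@H](O4)[C@H]2[C@@]12C=C[C@H](O)[C@@](C)(C(=O)O1)[C@H]2[C@@H]3C(=O)O | intermediate (not isolated)
11 | isolactone acid (19,2α-lactone, 1(10)-ene, 3β-OH, 7-carboxylic acid) | BrC[C@]14C[C@]23C[C@H]1C[C@H](O4)[C@H]2C1=C[C@H]5OC(=O)[C@](C)([C@H]5O)[C@H]1[C@@H]3C(=O)O | intermediate (not isolated)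
12 | 2α,3β-dihydroxy-1(10)-ene-7,19-dioic acid | BrC[C@]14C[C@]23C[C@H]1C[C@H](O4)[C@H]2C1=C[C@@H](O)[C@H](O)[C@@](C)(C(=O)O)[C@H]1[C@@H]3C(=O)O | intermediate
13 | diiodomethane | ICI | starting material
14 | 1α,10α-methano-2α,3β-dihydroxy-7,19-dioic acid | BrC[C@]14C[C@]23C[C@H]1C[C@H](O4)[C@H]2[C@@]16C[C@H]6[C@@H](O)[C@H](O)[C@@](C)(C(=O)O)[C@H]1[C@@H]3C(=O)O | intermediate
15 | 3β-hydroxy-1-ene 19,20-lactone 7-acid | BrC[C@]14C[C@]23C[C@H]1C[C@H](O4)[C@H]2[C@]12COC(=O)[C@](C)([C@@H](O)C=C1)[C@H]2[C@@H]3C(=O)O | intermediate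
16 | 1-en-3-one 19,20-lactone 7-acid | BrC[C@]14C[C@]23C[C@H]1C[C@H](O4)[C@H]2[C@]12COC(=O)[C@](C)(C(=O)C=C1)[C@H]2[C@@H]3C(=O)O | intermediate
17 | 2β-hydroxy-3-one | BrC[C@]14C[C@]23C[C@H]1C[C@H](O4)[C@H]2[C@]12COC(=O)[C@](C)(C(=O)[C@@H](O)C1)[C@H]2[C@@H]3C(=O)O | intermediate (not isolated)
18 | 2β,3β-diol with 17-bromo-11β,16-ether | BrC[C@]14C[C@]23C[C@H]1C[C@H](O4)[C@H]2[C@]12COC(=O)[C@](C)([C@@H](O)[C@@H](O)C1)[C@H]2[C@@H]3C(=O)O | intermediate
19 | CNP0302900.3 | C=C1C[C@]23C[C@H]1C[C@H](O)[C@H]2[C@]12COC(=O)[C@](C)([C@@H](O)[C@@H](O)C1)[C@H]2[C@@H]3C(=O)O | target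

## Step count and risks

Total steps: 13. Longest linear sequence: 13 (from gibberellic acid).

**Step 7 (alkoxy-radical etherification).** The tertiary C16 alkoxy radical can undergo β-scission (loss of the bromomethyl radical or opening of ring D) instead of abstracting H-11β, and the iodine oxidant may touch ring A. The fallback forms the C11 functional group as C–N first and closes the ether by carbonyl chemistry. It sets out from 8. Nitrosyl chloride in pyridine at −20 °C gives the nitrite ester F1. Photolysis in benzene (Barton reaction, no oxidant) transfers NO to C11 and, after tautomerisation, gives the 11-oxime F2. Deoximation with aqueous NaHSO3 then dilute HCl gives the 11-ketone, which closes onto the endo 16-OH as the 11-hydroxy-11,16-epoxide (hemiketal) F3. Ionic reduction with Et3SiH and BF3·OEt2 in CH2Cl2 at −78 °C returns to the route at 9.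

**Step 10 (proposed new lactonisation).** The cation may be captured elsewhere without return, eliminate, or suffer a pinacol-type hydride shift from C3 to give a 3-ketone; the allylic 3β-alcohol of the product may also ionise if the acid is left too long. The fallback uses known chemistry, sets out from 14, and passes the cyclopropane carbon to a soft external nucleophile before the C–O bond is made by substitution. 48 % aq HBr in Et2O at 0 °C (Julia–Johnson homoallylic rearrangement, in which bromide takes the cyclopropane CH2 carbon as C1=C2 forms) gives the 20-bromo-1-en-3β-ol-7,19-dioic acid F4. Cs2CO3 in DMF at 60 °C then closes the δ-lactone by intramolecular SN2 displacement of the primary bromide by the C19 carboxylate (the C17 bromide has no nucleophile within reach) and returns to the route at 15. This fallback does not remove the hydride-shift risk, because the HBr step passes through the same cation.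

**Step 12 (one-pot ring A endgame).** Possible failures are 1,2-reduction of the enone, retro-aldol loss of the 3-alkoxide, or the wrong C3 epimer. The fallback sets both carbinol centres in one dihydroxylation and sets out from 16. KBH(s-Bu)3 at −78 °C followed by PhNTf2 traps the enolate as the enol triflate F5. Pd(OAc)2, PPh3, Bu3N and HCO2H in DMF at 60 °C reduce it to the 2-ene F6. OsO4 (cat.) with N-methylmorpholine N-oxide dihydroxylates the exo (β) face, while the 16-ene is still masked, and returns to the route at 18.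

## Further compounds

F1 | step 7 | nitrite ester of 8 | BrC[C@]1(ON=O)C[C@]23C[C@H]1CC[C@H]2[C@@]12C=C[C@H](O[Si](C)(C)C(C)(C)C)[C@@](C)(C(=O)O1)[C@H]2[C@@H]3C(=O)OCC[Si](C)(C)C
F2 | step 7 | 11-oxime of the 17-bromo-16-hydroxy compound | BrC[C@]1(O)C[C@]23C[C@H]1CC(=NO)[C@H]2[C@@]12C=C[C@H](O[Si](C)(C)C(C)(C)C)[C@@](C)(C(=O)O1)[C@H]2[C@@H]3C(=O)OCC[Si](C)(C)C
F3 | step 7 | 11-hydroxy-11,16-epoxide (hemiketal) | BrC[C@]14C[C@]23C[C@H]1C[C@](O)(O4)[C@H]2[C@@]12C=C[C@H](O[Si](C)(C)C(C)(C)C)[C@@](C)(C(=O)O1)[C@H]2[C@@H]3C(=O)OCC[Si](C)(C)C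
F4 | step 10 | 20-bromo-1-en-3β-ol-7,19-dioic acid | BrC[C@]14C[C@]23C[C@H]1C[C@H](O4)[C@H]2[C@]1(CBr)C=C[C@H](O)[C@@](C)(C(=O)O)[C@H]1[C@@H]3C(=O)O
F5 | step 12 | 2-en-3-yl triflate | BrC[C@]14C[C@]23C[C@H]1C[C@H](O4)[C@H]2[C@]12COC(=O)[C@](C)(C(OS(=O)(=O)C(F)(F)F)=CC1)[C@H]2[C@@H]3C(=O)O
F6 | step 12 | 2-ene (3-deoxy) 19,20-lactone 7-acid | BrC[C@]14C[C@]23C[C@H]1C[C@H](O4)[C@H]2[C@]12COC(=O)[C@](C)(C=CC1)[C@H]2[C@@H]3C(=O)O
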